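**Retrosynthetic overview**

1. Target ⇐ quinoid 6H-isochromen-6-one with the full side chain: the last step puts oxygen on C7 and adds water anti at C8, setting both ring stereocentres.
2. Quinoid ⇐ 3-methyl-2-benzopyrylium salt + (S)-enal acid, joined by a Knoevenagel-type condensation that forms the C6′=C7′ alkene.
3. Pyrylium ⇐ isocoumarin ⇐ 2-methylindenone: a Baeyer–Villiger ring expansion (alkenyl carbon shifts from carbon to oxygen) turns the five-membered carbocycle into the six-membered oxygen ring.
4. Indenone ⇐ o-cresol + methacryloyl chloride; enal acid ⇐ (R)-β-butyrolactone + vinyl Grignard (inversion), then cross-metathesis with methacrolein.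
5. Ring order: benzene ring (purchased) → five-membered ketone ring → expanded to the pyranone/pyrylium ring → benzene ring dearomatized last.

Assumption: the target is read from the SMILES as the (3S,4E,6E) acid with a (7S,8R) trans-diol; the ligand antipode in step 10 that gives 7S has to be confirmed by experiment.

**Step 1**
Reactants: 1 o-cresol; 2 methacryloyl chloride
Product: 4 5-hydroxy-2,6-dimethyl-2,3-dihydro-1H-inden-1-one (racemic), via aryl isopropenyl ketone 3 (not isolated)
Conditions: TfOH (5 equiv), 1,2-dichloroethane, 0 °C → 80 °C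
Reagents that add atoms: none
Why: TfOH drives O-acylation/para-Fries acylation of the phenol and then Nazarov-type (Friedel–Crafts) closure of the protonated enone onto the less hindered ortho position (para to the methyl), and the racemic C2 centre is erased in step 4.

**Step 2**
Reactants: 4 5-hydroxy-2,6-dimethyl-2,3-dihydro-1H-inden-1-one
Product: 5 4-chloro-5-hydroxy-2,6-dimethyl-2,3-dihydro-1H-inden-1-one (racemic)
Conditions: NCS (1.05 equiv), TsOH·H2O (10 mol %), MeCN, rt
Reagents that add atoms: N-chlorosuccinimide, O=C1CCC(=O)N1Cl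
Why: Electrophilic aromatic chlorination goes to the only free position ortho to the phenol, because the para position carries the acyl group and the other ortho position the methyl.

**Step 3**
Reactants: 5 4-chloro-5-hydroxy-2,6-dimethyl-2,3-dihydro-1H-inden-1-one
Product: 6 4-chloro-2,6-dimethyl-1-oxo-2,3-dihydro-1H-inden-5-yl pivalate (racemic)
Conditions: PivCl, Et3N, DMAP (10 mol %), CH2Cl2, rt
Reagents that add atoms: pivaloyl chloride, CC(C)(C)C(=O)Cl
Why: DMAP-catalysed O-acylation gives an ester that removes the donor power of the phenol (so the aryl group will not out-compete the alkenyl group in step 5), blocks phenol oxidation, and is cleaved without an extra step in step 6.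

**Step 4**
Reactants: 6 4-chloro-2,6-dimethyl-1-oxo-2,3-dihydro-1H-inden-5-yl pivalate
Product: 8 4-chloro-2,6-dimethyl-1-oxo-1H-inden-5-yl pivalate, via α-bromo ketone 7 (not isolated)
Conditions: Br2 (1.05 equiv), AcOH, rt; evaporate; then Li2CO3, LiBr, DMF, 110 °C
Reagents that add atoms: none
Why: Acid-catalysed α-bromination at the only enolisable carbon followed by dehydrobromination gives the conjugated endocyclic 2-methylindenone.

**Step 5**
Reactants: 8 4-chloro-2,6-dimethyl-1-oxo-1H-inden-5-yl pivalate
Product: 9 5-chloro-3,7-dimethyl-1-oxo-1H-isochromen-6-yl pivalate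
Conditions: mCPBA (1.5 equiv), NaHCO3, CH2Cl2, 0 °C → rt
Reagents that add atoms: meta-chloroperoxybenzoic acid, O=C(OO)c1cccc(Cl)c1
Why: In this Baeyer–Villiger oxidation the Criegee adduct collapses by a 1,2-shift of the electron-rich 1-methylvinyl carbon from carbon to oxygen, in preference to the acyloxy-deactivated aryl carbon, expanding the five-membered enone ring to the six-membered isocoumarin that holds O2 between C1 and C3.

**Step 6**
Reactants: 9 5-chloro-3,7-dimethyl-1-oxo-1H-isochromen-6-yl pivalate
Product: 11 5-chloro-6-hydroxy-3,7-dimethylisochromenylium tetrafluoroborate, via lactol 10 (not isolated)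
Conditions: i-Bu2AlH (3.5 equiv), CH2Cl2, −78 °C; then HBF4·OEt2, MeOH, −78 °C → rt; precipitate with Et2O
Reagents that add atoms: tetrafluoroboric acid (diethyl etherate), [H+].F[B-](F)(F)F
Why: Hydride reduction takes the lactone to the lactol and cleaves the pivalate, and the strong acid ionises the lactol to the aromatic 2-benzopyrylium cation (lactone-to-lactol reduction followed by oxocarbenium formation).

**Step 7**
Reactants: 12 (R)-β-butyrolactone
Product: 13 (3S)-3-methylpent-4-enoic acid
Conditions: vinylmagnesium bromide (1.3 equiv), CuBr·SMe2 (10 mol %), THF/Me2S, −30 °C → 0 °C; aq. HCl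
Reagents that add atoms: vinylmagnesium bromide, C=C[Mg]Br
Why: Copper-catalysed Grignard opening of the β-lactone is an SN2 attack at the β-carbon (alkyl–oxygen cleavage) with inversion, so the (R)-lactone gives the (S)-configured methyl-bearing centre of the side chain.

**Step 8**
Reactants: 13 (3S)-3-methylpent-4-enoic acid; 14 methacrolein
Product: 15 (3S,4E)-3,5-dimethyl-6-oxohex-4-enoic acid
Conditions: methacrolein (5 equiv), RuCl2(H2IMes)(=CH-C6H4-2-OiPr) (Hoveyda–Grubbs second-generation catalyst, 5 mol %), CH2Cl2, 40 °C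
Reagents that add atoms: none
Why: Olefin cross-metathesis of the terminal alkene with excess methacrolein gives the trisubstituted enal with the thermodynamically favoured E geometry and does not touch the allylic stereocentre.

**Step 9**
Reactants: 11 5-chloro-6-hydroxy-3,7-dimethylisochromenylium tetrafluoroborate; 15 (3S,4E)-3,5-dimethyl-6-oxohex-4-enoic acid
Product: 16 (3S,4E,6E)-7-(5-chloro-7-methyl-6-oxo-6H-isochromen-3-yl)-3,5-dimethylhepta-4,6-dienoic acid
Conditions: NaOAc (1.5 equiv), AcOH, 50 °C
Reagents that add atoms: none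
Why: In this Knoevenagel-type condensation the 3-methyl group of the pyrylium reacts through its methylene anhydrobase with the aldehyde and loses water to give the E alkene, and the acetate buffer leaves the product as the neutral quinoid, which keeps the allylic stereocentre from epimerising.

**Step 10**
Reactants: 16 (3S,4E,6E)-7-(5-chloro-7-methyl-6-oxo-6H-isochromen-3-yl)-3,5-dimethylhepta-4,6-dienoic acid
Product: 18 (3S,4E,6E)-7-[(7S,8R)-5-chloro-7,8-dihydroxy-7-methyl-6-oxo-7,8-dihydro-6H-isochromen-3-yl]-3,5-dimethylhepta-4,6-dienoic acid, via 7,8-epoxide 17 (not isolated)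
Conditions: Sc(OTf)3 (10 mol %), chiral N,N′-dioxide ligand (C2-symmetric bis-N-oxide of 1,3-bis[2-(2,6-diisopropylphenylcarbamoyl)piperidin-1-yl]propane, 11 mol %, enantiomer giving the 7S product), 3-phenyl-2-(phenylsulfonyl)oxaziridine (1.2 equiv), CH2Cl2, −20 °C; then H2O (10 equiv), THF, 0 °C
Reagents that add atoms: 3-phenyl-2-(phenylsulfonyl)oxaziridine, O=S(=O)(c1ccccc1)N1OC1c1ccccc1; water, O
Why: Proposed new method: the quinoid is a pyrylium phenolate whose C7 (methyl-bearing, ortho to the oxygen; C5 is blocked by chlorine) is nucleophilic, so the scandium-bound phenolate held in the chiral ligand pocket should take oxygen from the oxaziridine on the Si face of C7 to give the 7,8-epoxide, which the Lewis acid opens at the oxocarbenium-stabilised C8 with water anti to the C7 oxygen to give the trans diol (7S,8R), while the oxaziridine leaves the side-chain diene alone; the closest known reaction type is the Sc(OTf)3/N,N′-dioxide-catalysed hydroxylative dearomatization of 2-naphthols with N-sulfonyl oxaziridines.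

**Compound list**

1 | o-cresol (2-methylphenol) | Cc1ccccc1O | starting material
2 | methacryloyl chloride | C=C(C)C(=O)Cl | starting material
3 | 1-(4-hydroxy-3-methylphenyl)-2-methylprop-2-en-1-one | C=C(C)C(=O)c1ccc(O)c(C)c1 | intermediate
4 | 5-hydroxy-2,6-dimethyl-2,3-dihydro-1H-inden-1-one (racemic) | CC1Cc2cc(O)c(C)cc2C1=O | intermediate
5 | 4-chloro-5-hydroxy-2,6-dimethyl-2,3-dihydro-1H-inden-1-one (racemic) | CC1Cc2c(Cl)c(O)c(C)cc2C1=O | intermediate
6 | 4-chloro-2,6-dimethyl-1-oxo-2,3-dihydro-1H-inden-5-yl pivalate (racemic) | CC1Cc2c(Cl)c(OC(=O)C(C)(C)C)c(C)cc2C1=O | intermediate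
7 | 2-bromo-4-chloro-2,6-dimethyl-1-oxo-2,3-dihydro-1H-inden-5-yl pivalate (racemic) | CC1(Br)Cc2c(Cl)c(OC(=O)C(C)(C)C)c(C)cc2C1=O | intermediate
8 | 4-chloro-2,6-dimethyl-1-oxo-1H-inden-5-yl pivalate | CC1=Cc2c(Cl)c(OC(=O)C(C)(C)C)c(C)cc2C1=O | intermediate
9 | 5-chloro-3,7-dimethyl-1-oxo-1H-isochromen-6-yl pivalate | CC1=Cc2c(Cl)c(OC(=O)C(C)(C)C)c(C)cc2C(=O)O1 | intermediate
10 | 5-chloro-3,7-dimethyl-1H-isochromene-1,6-diol (racemic lactol, present as its aluminium alkoxide) | CC1=Cc2c(Cl)c(O)c(C)cc2C(O)O1 | intermediate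
11 | 5-chloro-6-hydroxy-3,7-dimethylisochromenylium tetrafluoroborate | Cc1cc2c(Cl)c(O)c(C)cc2c[o+]1.F[B-](F)(F)F | intermediate
12 | (R)-β-butyrolactone, (4R)-4-methyloxetan-2-one | C[C@@H]1CC(=O)O1 | starting material
13 | (3S)-3-methylpent-4-enoic acid | C=C[C@@H](C)CC(=O)O | intermediate
14 | methacrolein | C=C(C)C=O | starting material
15 | (3S,4E)-3,5-dimethyl-6-oxohex-4-enoic acid | CC(/C=O)=C\[C@@H](C)CC(=O)O | intermediate
16 | (3S,4E,6E)-7-(5-chloro-7-methyl-6-oxo-6H-isochromen-3-yl)-3,5-dimethylhepta-4,6-dienoic acid | CC(/C=C/C1=CC2=C(Cl)C(=O)C(C)=CC2=CO1)=C\[C@@H](C)CC(=O)O | intermediate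
17 | (3S,4E,6E)-7-[(7S,8S)-5-chloro-7,8-epoxy-7-methyl-6-oxo-7,8-dihydro-6H-isochromen-3-yl]-3,5-dimethylhepta-4,6-dienoic acid | CC(/C=C/C1=CC2=C(Cl)C(=O)[C@@]3(C)O[C@H]3C2=CO1)=C\[C@@H](C)CC(=O)O | intermediate
18 | (3S,4E,6E)-7-[(7S,8R)-5-chloro-7,8-dihydroxy-7-methyl-6-oxo-7,8-dihydro-6H-isochromen-3-yl]-3,5-dimethylhepta-4,6-dienoic acid | CC(/C=C/C1=CC2=C(Cl)C(=O)[C@@](C)(O)[C@H](O)C2=CO1)=C\[C@@H](C)CC(=O)O | target

**Step count and risks**

Total step count: 10. Longest linear sequence: 8 (steps 1–6, 9, 10); the side chain (steps 7, 8) is made in parallel.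

The three steps most likely to fail:

Step 5 (aryl instead of alkenyl migration would give a coumarin, and epoxidation of the enone may compete). Fallback: give up the rearrangement and build the oxygen ring by cleavage and reclosure. Setting out from 6, NaBH4 in MeOH gives the indanol 4-chloro-1-hydroxy-2,6-dimethyl-2,3-dihydro-1H-inden-5-yl pivalate F1. TsOH in refluxing toluene dehydrates it to the indene 7-chloro-2,5-dimethyl-1H-inden-6-yl pivalate F2. Ozonolysis (O3, CH2Cl2/MeOH, −78 °C, then Me2S) cleaves the ring alkene to the keto aldehyde 2-chloro-4-formyl-6-methyl-3-(2-oxopropyl)phenyl pivalate F3. HBF4 in MeOH then closes the pyrylium ring and methanolyses the pivalate, which comes back to the route at 11.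

Step 9 (the 3-methyl group may be too sluggish, or the enal may self-condense or epimerise). Fallback: replace the condensation by a Horner–Wadsworth–Emmons olefination at the isocoumarin stage. Setting out from 9, NBS/AIBN in PhCF3 brominates the 3-methyl group to 3-(bromomethyl)-5-chloro-7-methyl-1-oxo-1H-isochromen-6-yl pivalate F4. Heating with P(OEt)3 (Arbuzov) gives 5-chloro-3-[(diethoxyphosphoryl)methyl]-7-methyl-1-oxo-1H-isochromen-6-yl pivalate F5. Its anion (LiN(SiMe3)2, 2.2 equiv, THF, −78 °C) with 15 gives (3S,4E,6E)-7-[5-chloro-7-methyl-1-oxo-6-(pivaloyloxy)-1H-isochromen-3-yl]-3,5-dimethylhepta-4,6-dienoic acid F6. i-Bu2AlH at −78 °C followed by aqueous acid and NaOAc buffer reduces the lactone, cleaves the pivalate and dehydrates the lactol, which comes back to the route at 16.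

Step 10 (the new step; the free acid may bind the scandium catalyst, enantioselectivity is untested, and the epoxide may undergo a 1,2-shift instead of hydration). Fallback with known chemistry: setting out from 16, oxidise with IBX in TFA/CH2Cl2 at rt (hypervalent-iodine hydroxylation of the 2-benzopyrylium at C7 without facial control), then add water. Because the side-chain centre is fixed, this gives 18 together with its diastereomer (3S,4E,6E)-7-[(7R,8S)-5-chloro-7,8-dihydroxy-7-methyl-6-oxo-7,8-dihydro-6H-isochromen-3-yl]-3,5-dimethylhepta-4,6-dienoic acid F7. The two are separated by preparative HPLC, which comes back to the route at 18 in at most half the yield.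

**Further compounds**

F1 | step 5 | 4-chloro-1-hydroxy-2,6-dimethyl-2,3-dihydro-1H-inden-5-yl pivalate (diastereomer mixture) | CC1Cc2c(Cl)c(OC(=O)C(C)(C)C)c(C)cc2C1O
F2 | step 5 | 7-chloro-2,5-dimethyl-1H-inden-6-yl pivalate | CC1=Cc2cc(C)c(OC(=O)C(C)(C)C)c(Cl)c2C1
F3 | step 5 | 2-chloro-4-formyl-6-methyl-3-(2-oxopropyl)phenyl pivalate | CC(=O)Cc1c(Cl)c(OC(=O)C(C)(C)C)c(C)cc1C=O
F4 | step 9 | 3-(bromomethyl)-5-chloro-7-methyl-1-oxo-1H-isochromen-6-yl pivalate | BrCC1=Cc2c(Cl)c(OC(=O)C(C)(C)C)c(C)cc2C(=O)O1
F5 | step 9 | 5-chloro-3-[(diethoxyphosphoryl)methyl]-7-methyl-1-oxo-1H-isochromen-6-yl pivalate | CCOP(=O)(CC1=Cc2c(Cl)c(OC(=O)C(C)(C)C)c(C)cc2C(=O)O1)OCC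
F6 | step 9 | (3S,4E,6E)-7-[5-chloro-7-methyl-1-oxo-6-(pivaloyloxy)-1H-isochromen-3-yl]-3,5-dimethylhepta-4,6-dienoic acid | CC(/C=C/C1=Cc2c(Cl)c(OC(=O)C(C)(C)C)c(C)cc2C(=O)O1)=C\[C@@H](C)CC(=O)O
F7 | step 10 | (3S,4E,6E)-7-[(7R,8S)-5-chloro-7,8-dihydroxy-7-methyl-6-oxo-7,8-dihydro-6H-isochromen-3-yl]-3,5-dimethylhepta-4,6-dienoic acid | CC(/C=C/C1=CC2=C(Cl)C(=O)[C@](C)(O)[C@@H](O)C2=CO1)=C\[C@@H](C)CC(=O)O
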